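**Retrosynthetic overview**

1. The acetate comes from a silyl ether, and the C4 methyl group from a late equatorial methylation of the ring A ester enolate (C4–H ester).
2. Ring A is opened by a (4+2) annulation of a ring B keto acid with a vinylphosphonium salt: a decarboxylative C3 radical addition makes C2–C3, and the ylide that results closes C1=C10 by Wittig olefination of the C10 ketone. C5 is fixed in the same operation by dynamic kinetic resolution.
3. Enabling feature: in ring A, C1H=, C2H2 and C3H2 carry no substituents. C1–C2 is therefore a bare two-carbon bridge between C10 (a ring B ketone carbon next to quaternary C9, enolisable only towards C5) and C3 (β to the C4 ester carbonyl, i.e. the CH2 of a succinate whose free carboxyl is a traceless radical precursor).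
4. The keto acid comes from a Mukaiyama–Michael addition of the ring B silyl enol ether to a fumarate mono-imide (C4–C5 bond), followed by imide hydrolysis.
5. Ring B is in hand first (2-methylcyclohexenone; asymmetric methyl conjugate addition sets C8; enolate alkylation with an iodide from methyl hydrogen (R)-3-methylglutarate sets C9 and brings C13); ring A is formed second.

Key step: step 11

Remark: the target is read as (4S,5R,8R,9S,13S) in terpenoid numbering (C4 quaternary ester carbon, C5 ring-fusion CH, C1=C10 alkene, C8 CHMe, C9 quaternary carbon with the side chain, C13 side-chain CHMe). This numbering is used throughout, and compound 1 is taken as a commercial enantiopure half-ester.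

**Route**

Step 1
Reactants: 1 (R)-5-methoxy-3-methyl-5-oxopentanoic acid
Product: 2 methyl (R)-5-hydroxy-3-methylpentanoate
Conditions: BH3·SMe2, THF, 0 °C to rt; MeOH quench
Reagents that add atoms: none
Why: Borane reduces the free carboxylic acid much faster than the methyl ester (chemoselective acid reduction), and the future C13 centre is carried over untouched from 1.

Step 2
Reactants: 2 methyl (R)-5-hydroxy-3-methylpentanoate
Product: 3 methyl (R)-5-[(tert-butyldimethylsilyl)oxy]-3-methylpentanoate
Conditions: TBSCl, imidazole, DMF, 0 °C to rt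
Reagents that add atoms: tert-butyldimethylsilyl chloride, CC(C)(C)[Si](C)(C)Cl
Why: Standard silylation of a primary alcohol, done at once so that the δ-hydroxy ester cannot lactonise.

Step 3
Reactants: 3 methyl (R)-5-[(tert-butyldimethylsilyl)oxy]-3-methylpentanoate
Product: 4 (S)-5-[(tert-butyldimethylsilyl)oxy]-3-methylpentan-1-ol
Conditions: LiAlH4, Et2O, 0 °C
Reagents that add atoms: none
Why: Hydride reduction of the ester to the primary alcohol, with the stereocentre unchanged (the descriptor changes only through the priority switch).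

Step 4
Reactants: 4 (S)-5-[(tert-butyldimethylsilyl)oxy]-3-methylpentan-1-ol
Product: 5 (R)-tert-butyl[(5-iodo-3-methylpentyl)oxy]dimethylsilane
Conditions: I2, PPh3, imidazole, CH2Cl2, 0 °C
Reagents that add atoms: iodine, II
Why: Appel-type iodination of a primary alcohol under buffered conditions that leave the silyl ether intact.

Step 5
Reactants: 6 2-methylcyclohex-2-en-1-one
Product: 8 [(3R)-2,3-dimethylcyclohex-1-en-1-yl]oxy-trimethylsilane, via dimethylaluminium enolate 7 (not isolated)
Conditions: Me3Al, copper thiophene-2-carboxylate (2 mol %, monovalent copper), chiral binaphthol-derived phosphoramidite ligand (4 mol %), Et2O, −30 °C; then TMSOTf, −30 °C to rt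
Reagents that add atoms: trimethylaluminium, C[Al](C)C; trimethylsilyl trifluoromethanesulfonate, C[Si](C)(C)OS(=O)(=O)C(F)(F)F
Why: Copper-catalysed asymmetric conjugate addition of methyl sets C8 under ligand control (the ligand enantiomer is chosen to give 3R), and O-silylation stores the regiodefined enolate as the tetrasubstituted silyl enol ether.

Step 6
Reactants: 8 [(3R)-2,3-dimethylcyclohex-1-en-1-yl]oxy-trimethylsilane; 5 (R)-tert-butyl[(5-iodo-3-methylpentyl)oxy]dimethylsilane
Product: 10 (2S,3R)-2-[(3S)-5-[(tert-butyldimethylsilyl)oxy]-3-methylpentyl]-2,3-dimethylcyclohexan-1-one, via lithium enolate 9 (not isolated)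
Conditions: MeLi, THF, 0 °C; then 5, HMPA, −40 °C to rt
Reagents that add atoms: none
Why: MeLi releases the regiodefined lithium enolate, which should be alkylated by the primary iodide on the face anti to the adjacent C8 methyl group (axial attack opposite the pseudoaxial methyl), setting quaternary C9 with the two ring methyl groups cis.

Step 7
Reactants: 10 (2S,3R)-2-[(3S)-5-[(tert-butyldimethylsilyl)oxy]-3-methylpentyl]-2,3-dimethylcyclohexan-1-one
Product: 12 [(5R,6S)-6-[(3S)-5-[(tert-butyldimethylsilyl)oxy]-3-methylpentyl]-5,6-dimethylcyclohex-1-en-1-yl]oxy-trimethylsilane, via lithium enolate 11 (not isolated)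
Conditions: LiN(iPr)2, THF, −78 °C; then TMSCl, −78 °C to 0 °C
Reagents that add atoms: chlorotrimethylsilane, C[Si](C)(C)Cl
Why: Because C9 is quaternary the ketone has a single enolisable side, so deprotonation and O-silylation give one regioisomer of the silyl enol ether.

Step 8
Reactants: 13 (E)-4-methoxy-4-oxobut-2-enoic acid; 14 1,3-oxazolidin-2-one
Product: 16 methyl (E)-4-oxo-4-(2-oxo-1,3-oxazolidin-3-yl)but-2-enoate, via mixed pivalic anhydride 15 (not isolated)
Conditions: PivCl, Et3N, THF, −20 °C; then 14, LiCl, −20 °C to rt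
Reagents that add atoms: none
Why: N-Acylation of the oxazolidinone through the mixed anhydride differentiates the two fumarate ends and gives an acceptor whose chelating imide end is the more activating one.

Step 9
Reactants: 12 [(5R,6S)-6-[(3S)-5-[(tert-butyldimethylsilyl)oxy]-3-methylpentyl]-5,6-dimethylcyclohex-1-en-1-yl]oxy-trimethylsilane; 16 methyl (E)-4-oxo-4-(2-oxo-1,3-oxazolidin-3-yl)but-2-enoate
Product: 17 methyl 2-[(3S,4R)-3-[(3S)-5-[(tert-butyldimethylsilyl)oxy]-3-methylpentyl]-3,4-dimethyl-2-oxocyclohexyl]-4-oxo-4-(2-oxo-1,3-oxazolidin-3-yl)butanoate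
Conditions: Sc(OTf)3 (10 mol %), (CF3)2CHOH, CH2Cl2, −78 °C to −20 °C
Reagents that add atoms: none
Why: Mukaiyama–Michael addition to the Lewis-acid-chelated imide occurs at the carbon β to the imide carbonyl (the one bearing the methyl ester), forming C4–C5 with the ester on C4 and the imide carbonyl on C3; the two new centres form as a mixture, which is harmless because C5 is corrected in step 11 and C4 is re-enolised in step 12.

Step 10
Reactants: 17 methyl 2-[(3S,4R)-3-[(3S)-5-[(tert-butyldimethylsilyl)oxy]-3-methylpentyl]-3,4-dimethyl-2-oxocyclohexyl]-4-oxo-4-(2-oxo-1,3-oxazolidin-3-yl)butanoate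
Product: 19 4-methoxy-3-[(3S,4R)-3-[(3S)-5-[(tert-butyldimethylsilyl)oxy]-3-methylpentyl]-3,4-dimethyl-2-oxocyclohexyl]-4-oxobutanoic acid, via peroxy acid 18 (not isolated)
Conditions: LiOH, H2O2, THF/H2O, 0 °C; then Na2SO3; then 1 M HCl
Reagents that add atoms: hydrogen peroxide, OO
Why: Lithium hydroperoxide cleaves the exocyclic imide carbonyl chemoselectively beside the methyl ester, and sulfite reduces the peracid to the free acid that serves as radical precursor.

Step 11
Reactants: 19 4-methoxy-3-[(3S,4R)-3-[(3S)-5-[(tert-butyldimethylsilyl)oxy]-3-methylpentyl]-3,4-dimethyl-2-oxocyclohexyl]-4-oxobutanoic acid; 20 vinyltriphenylphosphonium bromide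
Product: 23 methyl (5S,6R,8aS)-5-[(3S)-5-[(tert-butyldimethylsilyl)oxy]-3-methylpentyl]-5,6-dimethyl-1,2,3,5,6,7,8,8a-octahydronaphthalene-1-carboxylate, via phosphonium bromide 21 (not isolated), via ylide 22 (not isolated)
Conditions: 4CzIPN (3 mol %), Cs2CO3 (0.2 equiv), DMF, 450 nm LEDs, rt; then KOtBu, THF, 0 °C to 40 °C
Reagents that add atoms: none
Why: Proposed new method: the carboxylate of 19 is oxidised by photoexcited 4CzIPN and loses CO2, the primary C3 radical adds to the terminal carbon of 20 (C2–C3), the α-phosphonio radical is reduced by the reduced photocatalyst and protonated by further 19 to give 21, and KOtBu then forms ylide 22, which olefinates the ring B ketone (C1=C10). The closest known reactions are the photoredox radical addition to vinylphosphonium salts followed by Wittig olefination of aldehydes, and the anionic vinylphosphonium annulation (Michael addition, then intramolecular Wittig reaction). Ring A closes by 6-exo-trig attack of the ylide carbon on the C10 carbonyl, and collapse of the oxaphosphetane can place the alkene only at C1=C10, so the tetrasubstituted C5=C10 isomer is excluded. The one stereocentre fixed here, C5, should be set by dynamic kinetic resolution under control of the C8 methyl group: the α-keto centre epimerises under the basic conditions, and only the epimer with the C5 arm trans to the C8 methyl can accept the ylide at C10 from a chair with that methyl equatorial, whereas the other epimer must build a syn-axial contact between the C8 methyl and the new C10 substituent. The chemoselectivity needed is secured by the carboxylate being the only oxidisable group (radical at C3 only) and by the quaternary C9, which leaves the ketone with C5 as its only enolisable neighbour.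

Step 12
Reactants: 23 methyl (5S,6R,8aS)-5-[(3S)-5-[(tert-butyldimethylsilyl)oxy]-3-methylpentyl]-5,6-dimethyl-1,2,3,5,6,7,8,8a-octahydronaphthalene-1-carboxylate
Product: 25 methyl (1S,5S,6R,8aR)-5-[(3S)-5-[(tert-butyldimethylsilyl)oxy]-3-methylpentyl]-1,5,6-trimethyl-1,2,3,5,6,7,8,8a-octahydronaphthalene-1-carboxylate, via lithium ester enolate 24 (not isolated)
Conditions: LiN(iPr)2, THF, −78 °C to −20 °C; then MeI, DMPU, −78 °C to 0 °C
Reagents that add atoms: iodomethane, CI
Why: Alkylation of the exocyclic ester enolate of ring A, in which methyl iodide should enter on the equatorial face, syn to the axial C5 hydrogen and away from the axial hydrogens at C2 and C6, placing the methyl equatorial and the ester axial at C4 as in the target (substrate control by C5).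

Step 13
Reactants: 25 methyl (1S,5S,6R,8aR)-5-[(3S)-5-[(tert-butyldimethylsilyl)oxy]-3-methylpentyl]-1,5,6-trimethyl-1,2,3,5,6,7,8,8a-octahydronaphthalene-1-carboxylate
Product: 26 methyl (1S,5S,6R,8aR)-5-[(3S)-5-hydroxy-3-methylpentyl]-1,5,6-trimethyl-1,2,3,5,6,7,8,8a-octahydronaphthalene-1-carboxylate
Conditions: Bu4NF, THF, rt
Reagents that add atoms: none
Why: Fluoride cleavage of the primary silyl ether, to which the hindered axial methyl ester and the trisubstituted alkene are inert.

Step 14
Reactants: 26 methyl (1S,5S,6R,8aR)-5-[(3S)-5-hydroxy-3-methylpentyl]-1,5,6-trimethyl-1,2,3,5,6,7,8,8a-octahydronaphthalene-1-carboxylate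
Product: 27 methyl (1S,5S,6R,8aR)-5-[(3S)-5-(acetyloxy)-3-methylpentyl]-1,5,6-trimethyl-1,2,3,5,6,7,8,8a-octahydronaphthalene-1-carboxylate
Conditions: Ac2O, pyridine, DMAP (cat.), CH2Cl2, rt
Reagents that add atoms: acetic anhydride, CC(=O)OC(C)=O
Why: Acetylation of the primary alcohol completes the target without touching any stereocentre.

**Compound list**

1 | (R)-5-methoxy-3-methyl-5-oxopentanoic acid (methyl hydrogen (R)-3-methylglutarate) | COC(=O)C[C@H](C)CC(=O)O | starting material
2 | methyl (R)-5-hydroxy-3-methylpentanoate | COC(=O)C[C@H](C)CCO | intermediate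
3 | methyl (R)-5-[(tert-butyldimethylsilyl)oxy]-3-methylpentanoate | COC(=O)C[C@H](C)CCO[Si](C)(C)C(C)(C)C | intermediate
4 | (S)-5-[(tert-butyldimethylsilyl)oxy]-3-methylpentan-1-ol | OCC[C@H](C)CCO[Si](C)(C)C(C)(C)C | intermediate
5 | (R)-tert-butyl[(5-iodo-3-methylpentyl)oxy]dimethylsilane | ICC[C@H](C)CCO[Si](C)(C)C(C)(C)C | intermediate
6 | 2-methylcyclohex-2-en-1-one | CC1=CCCCC1=O | starting material
7 | dimethylaluminium (3R)-2,3-dimethylcyclohex-1-en-1-olate (not isolated) | C[Al](C)OC1=C(C)[C@H](C)CCC1 | intermediate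
8 | [(3R)-2,3-dimethylcyclohex-1-en-1-yl]oxy-trimethylsilane | C[Si](C)(C)OC1=C(C)[C@H](C)CCC1 | intermediate
9 | lithium (3R)-2,3-dimethylcyclohex-1-en-1-olate (not isolated) | [Li]OC1=C(C)[C@H](C)CCC1 | intermediate
10 | (2S,3R)-2-[(3S)-5-[(tert-butyldimethylsilyl)oxy]-3-methylpentyl]-2,3-dimethylcyclohexan-1-one | O=C1CCC[C@@H](C)[C@]1(C)CC[C@H](C)CCO[Si](C)(C)C(C)(C)C | intermediate
11 | lithium (5R,6S)-6-[(3S)-5-[(tert-butyldimethylsilyl)oxy]-3-methylpentyl]-5,6-dimethylcyclohex-1-en-1-olate (not isolated) | [Li]OC1=CCC[C@@H](C)[C@]1(C)CC[C@H](C)CCO[Si](C)(C)C(C)(C)C | intermediate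
12 | [(5R,6S)-6-[(3S)-5-[(tert-butyldimethylsilyl)oxy]-3-methylpentyl]-5,6-dimethylcyclohex-1-en-1-yl]oxy-trimethylsilane | C[Si](C)(C)OC1=CCC[C@@H](C)[C@]1(C)CC[C@H](C)CCO[Si](C)(C)C(C)(C)C | intermediate
13 | (E)-4-methoxy-4-oxobut-2-enoic acid (monomethyl fumarate) | COC(=O)/C=C/C(=O)O | starting material
14 | 1,3-oxazolidin-2-one | O=C1NCCO1 | starting material
15 | (E)-4-methoxy-4-oxobut-2-enoic pivalic anhydride (not isolated) | COC(=O)/C=C/C(=O)OC(=O)C(C)(C)C | intermediate
16 | methyl (E)-4-oxo-4-(2-oxo-1,3-oxazolidin-3-yl)but-2-enoate | COC(=O)/C=C/C(=O)N1CCOC1=O | intermediate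
17 | methyl 2-[(3S,4R)-3-[(3S)-5-[(tert-butyldimethylsilyl)oxy]-3-methylpentyl]-3,4-dimethyl-2-oxocyclohexyl]-4-oxo-4-(2-oxo-1,3-oxazolidin-3-yl)butanoate (mixture of epimers at C4 and C5) | O=C1C(C(CC(=O)N2CCOC2=O)C(=O)OC)CC[C@@H](C)[C@]1(C)CC[C@H](C)CCO[Si](C)(C)C(C)(C)C | intermediate
18 | 4-methoxy-3-[(3S,4R)-3-[(3S)-5-[(tert-butyldimethylsilyl)oxy]-3-methylpentyl]-3,4-dimethyl-2-oxocyclohexyl]-4-oxobutaneperoxoic acid (not isolated; epimer mixture) | O=C1C(C(CC(=O)OO)C(=O)OC)CC[C@@H](C)[C@]1(C)CC[C@H](C)CCO[Si](C)(C)C(C)(C)C | intermediate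
19 | 4-methoxy-3-[(3S,4R)-3-[(3S)-5-[(tert-butyldimethylsilyl)oxy]-3-methylpentyl]-3,4-dimethyl-2-oxocyclohexyl]-4-oxobutanoic acid (mixture of epimers at C4 and C5) | O=C1C(C(CC(=O)O)C(=O)OC)CC[C@@H](C)[C@]1(C)CC[C@H](C)CCO[Si](C)(C)C(C)(C)C | intermediate
20 | vinyltriphenylphosphonium bromide | C=C[P+](c1ccccc1)(c1ccccc1)c1ccccc1.[Br-] | starting material
21 | [5-methoxy-4-[(3S,4R)-3-[(3S)-5-[(tert-butyldimethylsilyl)oxy]-3-methylpentyl]-3,4-dimethyl-2-oxocyclohexyl]-5-oxopentyl]triphenylphosphonium bromide (not isolated; epimer mixture) | O=C1C(C(CCC[P+](c2ccccc2)(c2ccccc2)c2ccccc2)C(=O)OC)CC[C@@H](C)[C@]1(C)CC[C@H](C)CCO[Si](C)(C)C(C)(C)C.[Br-] | intermediate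
22 | methyl 2-[(3S,4R)-3-[(3S)-5-[(tert-butyldimethylsilyl)oxy]-3-methylpentyl]-3,4-dimethyl-2-oxocyclohexyl]-5-(triphenyl-λ5-phosphanylidene)pentanoate (not isolated; C5 epimerising) | O=C1C(C(CCC=P(c2ccccc2)(c2ccccc2)c2ccccc2)C(=O)OC)CC[C@@H](C)[C@]1(C)CC[C@H](C)CCO[Si](C)(C)C(C)(C)C | intermediate
23 | methyl (5S,6R,8aS)-5-[(3S)-5-[(tert-butyldimethylsilyl)oxy]-3-methylpentyl]-5,6-dimethyl-1,2,3,5,6,7,8,8a-octahydronaphthalene-1-carboxylate (mixture of epimers at C4, the ester-bearing carbon) | COC(=O)C1CCC=C2[C@H]1CC[C@@H](C)[C@]2(C)CC[C@H](C)CCO[Si](C)(C)C(C)(C)C | intermediate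
24 | lithium ester enolate of 23 (exocyclic C4=C(OMe)OLi; not isolated) | COC(O[Li])=C1CCC=C2[C@H]1CC[C@@H](C)[C@]2(C)CC[C@H](C)CCO[Si](C)(C)C(C)(C)C | intermediate
25 | methyl (1S,5S,6R,8aR)-5-[(3S)-5-[(tert-butyldimethylsilyl)oxy]-3-methylpentyl]-1,5,6-trimethyl-1,2,3,5,6,7,8,8a-octahydronaphthalene-1-carboxylate | COC(=O)[C@@]1(C)CCC=C2[C@H]1CC[C@@H](C)[C@]2(C)CC[C@H](C)CCO[Si](C)(C)C(C)(C)C | intermediate
26 | methyl (1S,5S,6R,8aR)-5-[(3S)-5-hydroxy-3-methylpentyl]-1,5,6-trimethyl-1,2,3,5,6,7,8,8a-octahydronaphthalene-1-carboxylate | COC(=O)[C@@]1(C)CCC=C2[C@H]1CC[C@@H](C)[C@]2(C)CC[C@H](C)CCO | intermediate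
27 | methyl (1S,5S,6R,8aR)-5-[(3S)-5-(acetyloxy)-3-methylpentyl]-1,5,6-trimethyl-1,2,3,5,6,7,8,8a-octahydronaphthalene-1-carboxylate | COC(=O)[C@@]1(C)CCC=C2[C@H]1CC[C@@H](C)[C@]2(C)CC[C@H](C)CCOC(C)=O | target

**Step count and risks**

Total step count: 14. Longest linear sequence: 12 steps (steps 1–4, 6, 7, 9–14).

Steps most likely to fail:

1. Step 11 (Proposed new method). What may go wrong: the ylide is quenched by proton transfer, enolises the hindered C10 ketone or is acylated by the neighbouring ester instead of closing the ring, and the funnelling of the C5 epimers through the faster-cyclising one stays incomplete. Fallback, from 19 back to 23, by known reactions: 19 is coupled with N-hydroxyphthalimide (DIC, DMAP) to the redox-active ester F1. Photoredox radical allylation with allyl phenyl sulfone (Ru(bpy)3(PF6)2, Hantzsch ester, iPr2NEt, blue light) gives the hex-5-enoate F2. Wittig methylenation of the ketone (Ph3PCH3Br, KOtBu, toluene, 80 °C) gives the methylidene diene F3; C5 equilibrates under these basic conditions, and the same syn-axial argument should favour attack on the epimer shown. Ring-closing metathesis with the second-generation Grubbs catalyst then closes C1=C10 with loss of ethylene and returns 23.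

2. Step 6. What may go wrong: alkylation of the hindered tetrasubstituted enolate by an unactivated primary iodide is slow, so proton transfer to the product scrambles the enolate regiochemistry and the facial selectivity at C9 erodes. Fallback, from 8 back to 10: Mukaiyama–Michael addition of 8 to acrolein (BF3·OEt2, CH2Cl2, −78 °C) gives the keto aldehyde F4 with the same anti sense. Wittig reaction with Ph3P=CHCO2Me gives the (E)-enoate F5. Copper-catalysed asymmetric conjugate addition of MeMgBr (CuBr·SMe2, Josiphos-type ferrocenyl diphosphine, t-BuOMe, −75 °C) sets C13 under catalyst control and gives the saturated ester F6. LiAlH4 reduces ester and ketone to the diol F7, selective silylation of the primary hydroxyl (TBSCl, imidazole) gives the mono-silyl ether F8, and Dess–Martin periodinane oxidation returns 10.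

3. Step 12. What may go wrong: poor facial selectivity in the alkylation of the ring A ester enolate by the small electrophile methyl iodide. Fallback, from 23 back to 25: 23 is converted (LiN(iPr)2, TMSCl) into the silyl ketene acetal F9. ZnBr2-catalysed alkylation with chloromethyl phenyl sulfide, a bulkier electrophile that reacts through an open transition state from the less hindered equatorial face, gives the phenylthiomethyl ester F10. Desulfurisation with deactivated Raney nickel returns 25.

**Further compounds**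

F1 | step 11 | 4-(1,3-dioxoisoindolin-2-yl) 1-methyl 2-[(3S,4R)-3-[(3S)-5-[(tert-butyldimethylsilyl)oxy]-3-methylpentyl]-3,4-dimethyl-2-oxocyclohexyl]butanedioate (epimer mixture at C4 and C5) | O=C1C(C(CC(=O)ON2C(=O)c3ccccc3C2=O)C(=O)OC)CC[C@@H](C)[C@]1(C)CC[C@H](C)CCO[Si](C)(C)C(C)(C)C
F2 | step 11 | methyl 2-[(3S,4R)-3-[(3S)-5-[(tert-butyldimethylsilyl)oxy]-3-methylpentyl]-3,4-dimethyl-2-oxocyclohexyl]hex-5-enoate (epimer mixture at C4 and C5) | O=C1C(C(CCC=C)C(=O)OC)CC[C@@H](C)[C@]1(C)CC[C@H](C)CCO[Si](C)(C)C(C)(C)C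
F3 | step 11 | methyl 2-[(1S,3S,4R)-3-[(3S)-5-[(tert-butyldimethylsilyl)oxy]-3-methylpentyl]-3,4-dimethyl-2-methylidenecyclohexyl]hex-5-enoate (epimers at C4) | C=C1[C@H](C(CCC=C)C(=O)OC)CC[C@@H](C)[C@]1(C)CC[C@H](C)CCO[Si](C)(C)C(C)(C)C
F4 | step 6 | 3-[(1S,6R)-1,6-dimethyl-2-oxocyclohexyl]propanal | O=C1CCC[C@@H](C)[C@]1(C)CCC=O
F5 | step 6 | methyl (E)-5-[(1S,6R)-1,6-dimethyl-2-oxocyclohexyl]pent-2-enoate | O=C1CCC[C@@H](C)[C@]1(C)CC/C=C/C(=O)OC
F6 | step 6 | methyl (3S)-5-[(1S,6R)-1,6-dimethyl-2-oxocyclohexyl]-3-methylpentanoate | O=C1CCC[C@@H](C)[C@]1(C)CC[C@H](C)CC(=O)OC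
F7 | step 6 | (3S)-5-[(1S,6R)-2-hydroxy-1,6-dimethylcyclohexyl]-3-methylpentan-1-ol (carbinol epimers) | OC1CCC[C@@H](C)[C@]1(C)CC[C@H](C)CCO
F8 | step 6 | (2S,3R)-2-[(3S)-5-[(tert-butyldimethylsilyl)oxy]-3-methylpentyl]-2,3-dimethylcyclohexan-1-ol (carbinol epimers) | OC1CCC[C@@H](C)[C@]1(C)CC[C@H](C)CCO[Si](C)(C)C(C)(C)C
F9 | step 12 | trimethylsilyl ketene acetal of 23 (exocyclic C4=C(OMe)OSiMe3, other centres as in 23) | COC(O[Si](C)(C)C)=C1CCC=C2[C@H]1CC[C@@H](C)[C@]2(C)CC[C@H](C)CCO[Si](C)(C)C(C)(C)C
F10 | step 12 | analogue of 25 with a phenylsulfanylmethyl group in place of the C4 methyl group (other centres as in 25) | COC(=O)[C@@]1(CSc3ccccc3)CCC=C2[C@H]1CC[C@@H](C)[C@]2(C)CC[C@H](C)CCO[Si](C)(C)C(C)(C)C
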